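## Retrosynthetic overview

1. Target 24 ⇒ C7–O(acyl) bond: radical acyloxylative dearomatisation of anhydrobase 23 with perester 10, as the last step; this sets C7.
2. 23 ⇒ o-alkynylbenzaldehyde 21 by 6-endo cycloisomerisation, which closes the pyran ring.
3. 21 ⇒ aryl bromide 16 + ethynyltrimethylsilane 19 + iodoenone 18 (two Sonogashira couplings in one flask); 16 ⇐ 3-bromophenol by C–H borylation/oxidation, formylation and C-methylation.
4. 10 ⇐ acid 9 ⇐ anti-aldol of a propanoyl oxazolidinone with (E)-2-methylbut-2-enal, which sets C2′ and C3′ and carries the E-alkene.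
5. Ring order: benzene ring (from 11) and cyclohexenone ring (from 17) are bought; pyran ring in step 11; the carbocycle is dearomatised in step 12.

Assumption: the recoverable oxazolidinone auxiliary is treated as a reagent (none of its atoms reach the target), and anhydrobase 23 is drawn as its 8-hydroxy-6-one tautomer.

## Route

Step 1
Reactants: 1 propanoyl chloride
Product: 2 (4R)-4-benzyl-3-propanoyl-1,3-oxazolidin-2-one
Conditions: (R)-4-benzyl-1,3-oxazolidin-2-one, n-BuLi, THF, −78 °C; then 1, −78 → 0 °C
Reagents that add atoms: (R)-4-benzyl-1,3-oxazolidin-2-one, O=C1N[C@H](Cc2ccccc2)CO1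
Why: N-acylation of the lithiated oxazolidinone by the acid chloride (Evans auxiliary loading); the auxiliary stereocentre is not touched.

Step 2
Reactants: 2 (4R)-4-benzyl-3-propanoyl-1,3-oxazolidin-2-one; 3 (E)-2-methylbut-2-enal
Product: 5 (4R)-4-benzyl-3-[(2S,3R,4E)-3-hydroxy-2,4-dimethylhex-4-enoyl]-1,3-oxazolidin-2-one, via trimethylsilyl ether 4 (not isolated)
Conditions: MgCl2 (10 mol%), Et3N (2 equiv), TMSCl (1.5 equiv), EtOAc, 23 °C, 24 h; then TFA (cat.), MeOH, 23 °C
Reagents that add atoms: none
Why: Magnesium-catalysed direct anti-aldol of an N-acyloxazolidinone (Evans MgCl2 anti-aldol) with a non-enolisable enal; by the chelated Z-enolate model the aldehyde adds to the face opposite the benzyl group through a boat-like transition state, which from the (R)-auxiliary predicts the (2S,3R) anti adduct, and silylation of the aldolate turns the magnesium over.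

Step 3
Reactants: 5 (4R)-4-benzyl-3-[(2S,3R,4E)-3-hydroxy-2,4-dimethylhex-4-enoyl]-1,3-oxazolidin-2-one
Product: 7 (2S,3R,4E)-3-hydroxy-2,4-dimethylhex-4-enoic acid, via peroxy acid 6 (not isolated)
Conditions: LiOH, H2O2, THF/H2O 3:1, 0 °C; then Na2SO3; then HCl to pH 3
Reagents that add atoms: hydrogen peroxide, OO
Why: Hydroperoxide attacks the exocyclic imide carbonyl selectively (LiOOH auxiliary cleavage) and sulfite reduces the percarboxylate before acidification, so the alkene is not epoxidised and neither stereocentre is touched.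

Step 4
Reactants: 7 (2S,3R,4E)-3-hydroxy-2,4-dimethylhex-4-enoic acid
Product: 9 (2S,3R,4E)-3-acetoxy-2,4-dimethylhex-4-enoic acid, via mixed anhydride 8 (not isolated)
Conditions: Ac2O, pyridine, DMAP (cat.), CH2Cl2, 0 → 23 °C; then H2O, 23 °C
Reagents that add atoms: acetic anhydride, CC(=O)OC(C)=O
Why: DMAP-catalysed acetylation of the secondary allylic alcohol; the mixed anhydride formed at the carboxyl group is hydrolysed on aqueous work-up, and no stereocentre is involved at this temperature.

Step 5
Reactants: 9 (2S,3R,4E)-3-acetoxy-2,4-dimethylhex-4-enoic acid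
Product: 10 tert-butyl (2S,3R,4E)-3-acetoxy-2,4-dimethylhex-4-eneperoxoate
Conditions: t-BuOOH (decane solution), DCC, DMAP (5 mol%), CH2Cl2, −10 → 0 °C
Reagents that add atoms: tert-butyl hydroperoxide, CC(C)(C)OO
Why: Steglich-type carbodiimide coupling of the acid with the hydroperoxide gives the perester below 0 °C without base strong enough to epimerise C2 or eliminate the β-acetate.

Step 6
Reactants: 11 3-bromophenol
Product: 13 5-bromobenzene-1,3-diol, via aryl boronate 12 (not isolated)
Conditions: HBpin (2.5 equiv), [Ir(OMe)(cod)]2 (1.5 mol%), 4,4′-di-tert-butyl-2,2′-bipyridine (3 mol%), THF, 80 °C; then KHSO5 (as 2KHSO5·KHSO4·K2SO4), acetone/H2O, 23 °C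
Reagents that add atoms: potassium peroxymonosulfate KHSO5, [K+].[O-]S(=O)(=O)OO
Why: One-pot iridium-catalysed C–H borylation/oxidation: the phenol is O-borylated in situ, the sterically governed borylation takes the only C–H with no ortho substituent (C5), and the C–B bond is oxidised to the phenol.

Step 7
Reactants: 13 5-bromobenzene-1,3-diol
Product: 15 2-bromo-4,6-dihydroxybenzaldehyde, via iminium chloride 14 (not isolated)
Conditions: POCl3, DMF, MeCN, −15 → 23 °C; then H2O, 50 °C
Reagents that add atoms: N,N-dimethylformamide, CN(C)C=O; water, O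
Why: Vilsmeier–Haack formylation of the resorcinol para to one hydroxyl and ortho to the other, the same position taken in 5-alkylresorcinols; the iminium salt is hydrolysed to the aldehyde.

Step 8
Reactants: 15 2-bromo-4,6-dihydroxybenzaldehyde
Product: 16 6-bromo-2,4-dihydroxy-3-methylbenzaldehyde
Conditions: MeI (1.1 equiv), KOH (2.2 equiv), MeOH/H2O, 0 → 23 °C
Reagents that add atoms: iodomethane, CI
Why: Nuclear C-methylation of the resorcylaldehyde dianion at the carbon between the two phenoxide oxygens, as known for β-resorcylaldehyde and resacetophenone; the other free ring carbon is shielded by bromine.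

Step 9
Reactants: 17 3-methylcyclohex-2-en-1-one
Product: 18 2-iodo-3-methylcyclohex-2-en-1-one
Conditions: I2, pyridine/CH2Cl2 1:1, 0 → 23 °C, dark
Reagents that add atoms: iodine, [I][I]
Why: α-Iodination of the enone by conjugate addition of pyridine, iodination of the enolate and elimination (Baylis–Hillman-type α-halogenation).

Step 10
Reactants: 16 6-bromo-2,4-dihydroxy-3-methylbenzaldehyde; 19 ethynyltrimethylsilane; 18 2-iodo-3-methylcyclohex-2-en-1-one
Product: 21 2,4-dihydroxy-3-methyl-6-[(2-methyl-6-oxocyclohex-1-en-1-yl)ethynyl]benzaldehyde, via silylalkyne 20 (not isolated)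
Conditions: 19 (1.1 equiv), PdCl2(PPh3)2 (5 mol%), CuI (10 mol%), Et3N, DMF, 60 °C; N2 purge; then 18, CsF, 23 → 40 °C
Reagents that add atoms: none
Why: Two Sonogashira couplings in one flask: the aldehyde-activated aryl bromide takes the silylalkyne first, then fluoride unmasks the alkyne in situ (sila-Sonogashira) and the much more reactive alkenyl iodide couples near room temperature.

Step 11
Reactants: 21 2,4-dihydroxy-3-methyl-6-[(2-methyl-6-oxocyclohex-1-en-1-yl)ethynyl]benzaldehyde
Product: 23 8-hydroxy-7-methyl-3-(2-methyl-6-oxocyclohex-1-en-1-yl)-6H-isochromen-6-one, via benzopyrylium trifluoroacetate 22 (not isolated)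
Conditions: Au(OAc)3 (5 mol%), CF3CO2H/ClCH2CH2Cl 1:10, 23 °C, 10 min; evaporate; then CH2Cl2/pH 7 KH2PO4–K2HPO4 buffer, 0 °C, used at once
Reagents that add atoms: none
Why: Gold-catalysed cycloisomerisation of an o-alkynylbenzaldehyde: alkyne activation triggers 6-endo attack of the aldehyde oxygen to the aromatic 6,8-dihydroxy-2-benzopyrylium, and neutralisation removes a phenolic proton to give the quinone-methide-type anhydrobase.

Step 12
Reactants: 23 8-hydroxy-7-methyl-3-(2-methyl-6-oxocyclohex-1-en-1-yl)-6H-isochromen-6-one; 10 tert-butyl (2S,3R,4E)-3-acetoxy-2,4-dimethylhex-4-eneperoxoate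
Product: 24 (7S)-7-methyl-3-(2-methyl-6-oxocyclohex-1-en-1-yl)-6,8-dioxo-7,8-dihydro-6H-isochromen-7-yl (2S,3R,4E)-3-acetoxy-2,4-dimethylhex-4-enoate
Conditions: Cu(MeCN)4PF6 (10 mol%), t-Bu-box (12 mol%, enantiomer matched to the required 7S configuration), 10 (1.3 equiv, slow addition), acetone, −20 → 23 °C, Ar, dark
Reagents that add atoms: none
Why: Proposed new method: monovalent copper cleaves the O–O bond of perester 10 to a tert-butoxyl radical and a bisoxazoline-bound divalent copper carboxylate; tert-butoxyl abstracts the weak enolic O–H of 23, and the resulting radical has its carbon spin at C7, between the two carbonyls of the vinylogous 2-methyl-1,3-dione; this tertiary radical is captured by the divalent copper carboxylate and collapses through a trivalent copper intermediate to the C7–O ester bond, returning monovalent copper; the closest known reaction types are the Kharasch–Sosnovsky perester acyloxylation (enantioselective with copper–bisoxazoline catalysts) and the two-electron Wessely-type acyloxylation of benzopyrylium anhydrobases at this same carbon; C7 is set in the C–O-forming event by the chiral ligand acting together with the chiral carboxylate, but the sense of induction cannot be predicted, so a two-run screen settles the choice of ligand enantiomer, and the 7R epimer is a diastereomer that chromatography removes.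

## Compound list

1 | propanoyl chloride | CCC(=O)Cl | starting material
2 | (4R)-4-benzyl-3-propanoyl-1,3-oxazolidin-2-one | CCC(=O)N1[C@H](Cc2ccccc2)COC1=O | intermediate
3 | (E)-2-methylbut-2-enal | C/C=C(\C)C=O | starting material
4 | (4R)-4-benzyl-3-[(2S,3R,4E)-2,4-dimethyl-3-(trimethylsilyloxy)hex-4-enoyl]-1,3-oxazolidin-2-one | C/C=C(\C)[C@H](O[Si](C)(C)C)[C@H](C)C(=O)N1[C@H](Cc2ccccc2)COC1=O | intermediate
5 | (4R)-4-benzyl-3-[(2S,3R,4E)-3-hydroxy-2,4-dimethylhex-4-enoyl]-1,3-oxazolidin-2-one | C/C=C(\C)[C@H](O)[C@H](C)C(=O)N1[C@H](Cc2ccccc2)COC1=O | intermediate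
6 | (2S,3R,4E)-3-hydroxy-2,4-dimethylhex-4-eneperoxoic acid | C/C=C(\C)[C@H](O)[C@H](C)C(=O)OO | intermediate
7 | (2S,3R,4E)-3-hydroxy-2,4-dimethylhex-4-enoic acid | C/C=C(\C)[C@H](O)[C@H](C)C(=O)O | intermediate
8 | acetic (2S,3R,4E)-3-acetoxy-2,4-dimethylhex-4-enoic anhydride | C/C=C(\C)[C@H](OC(C)=O)[C@H](C)C(=O)OC(C)=O | intermediate
9 | (2S,3R,4E)-3-acetoxy-2,4-dimethylhex-4-enoic acid | C/C=C(\C)[C@H](OC(C)=O)[C@H](C)C(=O)O | intermediate
10 | tert-butyl (2S,3R,4E)-3-acetoxy-2,4-dimethylhex-4-eneperoxoate | C/C=C(\C)[C@H](OC(C)=O)[C@H](C)C(=O)OOC(C)(C)C | intermediate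
11 | 3-bromophenol | Oc1cccc(Br)c1 | starting material
12 | 2-[3-bromo-5-(4,4,5,5-tetramethyl-1,3,2-dioxaborolan-2-yloxy)phenyl]-4,4,5,5-tetramethyl-1,3,2-dioxaborolane | CC1(C)OB(Oc2cc(Br)cc(B3OC(C)(C)C(C)(C)O3)c2)OC1(C)C | intermediate
13 | 5-bromobenzene-1,3-diol | Oc1cc(O)cc(Br)c1 | intermediate
14 | N-[(2-bromo-4,6-dihydroxyphenyl)methylidene]-N-methylmethanaminium chloride | C[N+](C)=Cc1c(O)cc(O)cc1Br.[Cl-] | intermediate
15 | 2-bromo-4,6-dihydroxybenzaldehyde | O=Cc1c(O)cc(O)cc1Br | intermediate
16 | 6-bromo-2,4-dihydroxy-3-methylbenzaldehyde | Cc1c(O)cc(Br)c(C=O)c1O | intermediate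
17 | 3-methylcyclohex-2-en-1-one | CC1=CC(=O)CCC1 | starting material
18 | 2-iodo-3-methylcyclohex-2-en-1-one | CC1=C(I)C(=O)CCC1 | intermediate
19 | ethynyltrimethylsilane | C#C[Si](C)(C)C | starting material
20 | 2,4-dihydroxy-3-methyl-6-[(trimethylsilyl)ethynyl]benzaldehyde | Cc1c(O)cc(C#C[Si](C)(C)C)c(C=O)c1O | intermediate
21 | 2,4-dihydroxy-3-methyl-6-[(2-methyl-6-oxocyclohex-1-en-1-yl)ethynyl]benzaldehyde | Cc1c(O)cc(C#CC2=C(C)CCCC2=O)c(C=O)c1O | intermediate
22 | 6,8-dihydroxy-7-methyl-3-(2-methyl-6-oxocyclohex-1-en-1-yl)isochromenylium trifluoroacetate | Cc1c(O)cc2cc(C3=C(C)CCCC3=O)[o+]cc2c1O.[O-]C(=O)C(F)(F)F | intermediate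
23 | 8-hydroxy-7-methyl-3-(2-methyl-6-oxocyclohex-1-en-1-yl)-6H-isochromen-6-one | CC1=C(O)C2=COC(C3=C(C)CCCC3=O)=CC2=CC1=O | intermediate
24 | (7S)-7-methyl-3-(2-methyl-6-oxocyclohex-1-en-1-yl)-6,8-dioxo-7,8-dihydro-6H-isochromen-7-yl (2S,3R,4E)-3-acetoxy-2,4-dimethylhex-4-enoate | C/C=C(\C)[C@H](OC(C)=O)[C@H](C)C(=O)O[C@@]1(C)C(=O)C=C2C=C(C3=C(C)CCCC3=O)OC=C2C1=O | target

## Step count and risks

Total steps: 12. Longest linear sequence: 6 steps (steps 1, 2, 3, 4, 5, 12, or equally steps 6, 7, 8, 10, 11, 12).

The three steps most likely to fail: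

Step 12 (radical C7–O bond formation; untested reaction, uncertain facial control at C7, possible radical dimerisation). The fallback sets out from 21 and returns to the route at 24, using acid 9 as the acyl donor. Phenol 21 is oxygenated at the carbon between its two hydroxyls by the dioxygen adduct of Cu(MeCN)4PF6 and (+)-sparteine (iPr2NEt, DMAP, O2, CH2Cl2, −78 → −10 °C). This is the ligand series that gives the 7S arrangement in non-halogenated azaphilones, recalled from memory and to be confirmed. The product is (3R)-2,3-dihydroxy-3-methyl-6-[(2-methyl-6-oxocyclohex-1-en-1-yl)ethynyl]-4-oxocyclohexa-1,5-diene-1-carbaldehyde F1. Its pyran ring closes with the copper salt already present under KH2PO4/K2HPO4 buffer in MeCN to give (7S)-7-hydroxy-7-methyl-3-(2-methyl-6-oxocyclohex-1-en-1-yl)-6H-isochromene-6,8(7H)-dione F2. Steglich esterification of the tertiary alcohol of F2 with 9 (DCC, DMAP, CH2Cl2, 23 °C) gives 24.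

Step 11 (the enone carbonyl can compete with the aldehyde for the gold-activated alkyne and give a furan; the anhydrobase is sensitive to water and to handling). The fallback sets out from 21 and returns at 24, using perester 10. The order of events is reversed: the copper/perester radical acyloxylation of step 12 (with the ligand enantiomer that furnishes F3) is run on phenol 21 itself, whose phenoxyl radical carries its spin at the methyl-bearing carbon between the two oxygens. This gives (1R)-3-formyl-2-hydroxy-1-methyl-4-[(2-methyl-6-oxocyclohex-1-en-1-yl)ethynyl]-6-oxocyclohexa-2,4-dien-1-yl (2S,3R,4E)-3-acetoxy-2,4-dimethylhex-4-enoate F3. This non-aromatic vinylogous acid then closes its pyran ring under CuI and KH2PO4/K2HPO4 buffer in MeCN at 23 °C, without gold, without CF3CO2H and without an isolated anhydrobase, to give 24.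

Step 10 (one-flask double coupling with free phenols, an aldehyde and a base-sensitive iodoenone in the presence of fluoride). The fallback sets out from 18 and 19 and returns at 21. The alkyne is built on the enone partner instead, with every intermediate isolated. Sonogashira coupling of 18 with 19 (PdCl2(PPh3)2, CuI, iPr2NH, THF, 23 °C) gives 3-methyl-2-[(trimethylsilyl)ethynyl]cyclohex-2-en-1-one F4. Methanolysis (K2CO3, MeOH, 0 °C) gives 2-ethynyl-3-methylcyclohex-2-en-1-one F5. A second Sonogashira coupling of F5 with aryl bromide 16 (PdCl2(PPh3)2, CuI, Et3N, DMF, 60 °C) gives 21.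

## Further compounds

F1 | step 12 | (3R)-2,3-dihydroxy-3-methyl-6-[(2-methyl-6-oxocyclohex-1-en-1-yl)ethynyl]-4-oxocyclohexa-1,5-diene-1-carbaldehyde | O[C@@]1(C)C(=O)C=C(C#CC2=C(C)CCCC2=O)C(C=O)=C1O
F2 | step 12 | (7S)-7-hydroxy-7-methyl-3-(2-methyl-6-oxocyclohex-1-en-1-yl)-6H-isochromene-6,8(7H)-dione | O[C@@]1(C)C(=O)C=C2C=C(C3=C(C)CCCC3=O)OC=C2C1=O
F3 | step 11 | (1R)-3-formyl-2-hydroxy-1-methyl-4-[(2-methyl-6-oxocyclohex-1-en-1-yl)ethynyl]-6-oxocyclohexa-2,4-dien-1-yl (2S,3R,4E)-3-acetoxy-2,4-dimethylhex-4-enoate | C/C=C(\C)[C@H](OC(C)=O)[C@H](C)C(=O)O[C@@]1(C)C(=O)C=C(C#CC2=C(C)CCCC2=O)C(C=O)=C1O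
F4 | step 10 | 3-methyl-2-[(trimethylsilyl)ethynyl]cyclohex-2-en-1-one | CC1=C(C#C[Si](C)(C)C)C(=O)CCC1
F5 | step 10 | 2-ethynyl-3-methylcyclohex-2-en-1-one | CC1=C(C#C)C(=O)CCC1
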